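The reading at 2.0 h comes after the last earlier reading at 80.0 min, and single product in the south-west run gains only 1.1 percentage points from 50.0 min on. So I treat each flask as stopped and ask what stops it.

| flask | substrate | partner | remark | time |
|---|---|---|---|---|
| south-west | 0.40 M | 0.98 equiv | run made earlier |  |
| north | 0.40 M | 1.4 equiv | run made earlier |  |
| blue | 0.40 M | 1.00 equiv |  | 2.0 h |
| amber | 0.40 M | 2.50 equiv |  | 2.0 h |
| grey | 0.40 M | 0.800 equiv |  | 2.0 h |

| run | time / min | bis adduct / % | single product / % |
|---|---|---|---|
| south-west | 15.0 | 0 | 17.8 |
| south-west | 30.0 | 1.1 | 25.3 |
| south-west | 50.0 | 3.4 | 26.4 |
| south-west | 60.0 | 2.3 | 26.8 |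
| south-west | 80.0 | 1.1 | 27.5 |
| north | 15.0 | 0.6 | 22.1 |
| north | 30.0 | 0 | 30.7 |
| north | 50.0 | 2.1 | 36.6 |
| north | 60.0 | 2.7 | 37.3 |
| north | 80.0 | 0.4 | 39.7 |

(readings scatter by 1 percentage point)

- a reading or a percentage of single product counts all its forms, free or not

- which of these holds the largest part of the substrate at the end of blue (substrate / single product / bis adduct)
- which of these holds the largest part of the substrate at the end of amber (substrate / single product / bis adduct)
- which of these holds the largest part of the substrate at the end of grey (substrate / single product / bis adduct)
- amount of bis adduct at the end of amber, in percent of the substrate charged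

Substrate remains in both runs, yet more partner gives more product, so I suppose partner also decays first-order. Count substrate turnovers as L, the natural logarithm of substrate charged over substrate left. Each turnover then costs a fixed waste ρ in equivalents, so a flask that has stopped for want of partner obeys E = X + ρL, where E is the equivalents charged and X the fraction of substrate turned (single product plus bis adduct). ρ is partner lost over partner taken by substrate at the start, a selectivity factor, with substrate concentration beneath it.

The last readings give 2.06 for south-west and 1.95 for north. Their mean, 2.00, is my waste ratio. Is one number enough? South-west's value with north's X returns E = 1.46 against 1.4 equiv charged, which I accept.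

Solving the rule leaves substrate at 70.4% in blue, 39.0% in amber and 75.7% in grey. The rule does not split the turned substrate; the highest reading of bis adduct, in the south-west run, is 3.4%, so I expect a few percent in amber. Substrate therefore leads in blue and grey, and single product leads in amber.

The forecast reads the levelling off as something that “points to a reversible first addition” and gives substrate for blue, single product for amber, substrate for grey and 6% of bis adduct in amber.

Substrate ends at 69.2% in blue, 37.2% in amber and 74.7% in grey; amber holds single product 58.0% and bis adduct 4.77%, so the forecast holds.

    substrate + partner → single product (k = 0.0490 L mol⁻¹ min⁻¹)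
    partner → decomposed reagent (k = 0.0360 min⁻¹)
    partner + single product → bis adduct (k = 0.130 L mol⁻¹ min⁻¹)
    crystals ⇌ single product, rate k4*(cs4 - [single product]) while solid is left; crystals form when [single product] > cs4 (solubility = 4.10 mM, k = 1.90 min⁻¹)

At the start of amber, partner goes to decomposed reagent 1.8 times as fast as it goes to substrate, and by 2.00 h partner stands at 0.419% of its charge, with bis adduct still 4.78% at 20.0 h. Amber's neighbour at 1.0 M substrate, same equivalents, has ρ scaled to 0.802, which leaves 13.1% substrate; that flask ends with 12.6%.

The earlier runs and the new flask were generated by integration with made-up constants, and the scatter is random.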